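**Plan**

- Retrosynthesis: cut the upper C4–C8 interflavan bond (gallocatechin C4 cation + dimer), then the lower C4–C8 bond (middle-unit flavan-4-yl cation from a flavan-3,4-diol + benzylated catechin), then the C2–C3 bond of the middle C ring.
- The middle C ring (O1, C2, C3, C4, C4a, C8a) is made at the chroman-4-one oxidation level by ring contraction of a seven-membered 1,3-benzodioxepin-5-one acetal (O1–C2–O3–C3–C4(=O)–C4a–C8a). O3 leaves the ring and stays as the 3-OH.
- Enabling feature: C2 lies between O1 and the electron-rich 3,4-dioxygenated B ring, so it is an acetal carbon that ionises to a benzylic oxocarbenium ion with no β-hydrogen. C3 is α to the C4 carbonyl and enolisable, so an intramolecular oxocarbenium–enol union forges C2–C3.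
- Forward order: hydroxyketone + aldehyde → acetal → ring contraction (sets C2 and C3) → C4=O to C4–OH → coupling with the bottom unit → coupling with the top electrophile → global hydrogenolysis.
- Stereochemistry: middle C2 by the chiral acid catalyst, C3 relayed trans in the same event, C4 of the middle and top units by attack anti to the 3-oxygen on the flavan-4-yl cations (3,4-trans). Top and bottom C2/C3 are bought (chiral-pool flavan-3-ols).

Key step: step 3

Remark: the target is read as gallocatechin-(4α→8)-catechin-(4α→8)-catechin, each C ring 2R and 2,3-trans-3,4-trans; compound 1 and both flavan-3-ols are taken as purchasable.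

**Route**

Step 1
Reactants: 1 1-[2,4-bis(benzyloxy)-6-hydroxyphenyl]ethan-1-one
Product: 4 1-[2,4-bis(benzyloxy)-6-hydroxyphenyl]-2-hydroxyethan-1-one, via bis-TMS enol ether 2 (not isolated), via bis-TMS siloxy ketone 3 (not isolated)
Conditions: TMSOTf (2.3 eq), Et3N (3 eq), CH2Cl2, 0 °C; then mCPBA (1.1 eq), CH2Cl2/hexane, -15 °C; then 1 M HCl, THF, rt
Reagents that add atoms: mCPBA OOC(=O)c1cccc(Cl)c1
Why: Rubottom oxidation: the methyl ketone is the only enolisable site, its silyl enol ether is epoxidised at the electron-rich C=C, and silyl shift followed by hydrolysis should give the α-hydroxy ketone (no stereocentre formed).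

Step 2
Reactants: 4 1-[2,4-bis(benzyloxy)-6-hydroxyphenyl]-2-hydroxyethan-1-one; 5 3,4-bis(benzyloxy)benzaldehyde
Product: 6 (±)-6,8-bis(benzyloxy)-2-[3,4-bis(benzyloxy)phenyl]-2H-1,3-benzodioxepin-5(4H)-one
Conditions: 5 (1.1 eq), i-PrOSiMe3 (2.5 eq), TMSOTf (10 mol%), CH2Cl2, -78 to -30 °C; pyridine quench; Et3N-deactivated silica
Reagents that add atoms: none
Why: Noyori acetalisation with in situ silylation should close the seven-membered mixed aryl alkyl acetal under kinetic low-temperature conditions, driven by siloxane formation; the acetal carbon forms racemic, which is harmless because it is ionised in step 3.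

Step 3
Reactants: 6 (±)-6,8-bis(benzyloxy)-2-[3,4-bis(benzyloxy)phenyl]-2H-1,3-benzodioxepin-5(4H)-one
Product: 7 (2R,3R)-5,7-bis(benzyloxy)-2-[3,4-bis(benzyloxy)phenyl]-3-hydroxychroman-4-one
Conditions: 3,3'-bis(2,4,6-triisopropylphenyl)-BINOL N-triflyl phosphoramide (10 mol%, the enantiomer that gives the 2R,3R ketol), 5 Å MS, toluene (0.02 M), 40 °C
Reagents that add atoms: none
Why: Proposed new method: the chiral acid protonates the alkyl acetal oxygen (the future 3-OH oxygen) and the bond from the acetal carbon (future C2) to this oxygen ionises to an O1-bound benzylic oxocarbenium ion, stabilised by O1 and the 3,4-dialkoxyphenyl ring and unable to eliminate because it has no β-hydrogen, held as a contact ion pair while the liberated α-hydroxy ketone enolises to its enediol. The enediol α-carbon (future C3) then attacks C2 in a 6-(enolendo)-endo-trig closure that forms C2–C3 and contracts the seven-membered 1,3-benzodioxepinone ring to the six-membered chromanone ring with the oxygen expelled from the ring as the 3-hydroxyl, a net 1,2 O-to-C shift driven by C–C bond formation and regeneration of the aryl ketone. The closest known reaction type is the chiral phosphoric acid-catalysed Petasis–Ferrier-type ring contraction of seven-membered cyclic vinyl acetals, together with acetal-based Mukaiyama aldol and Prins ring closures. C2 is set by the chiral counter-anion shielding one face of the planar oxocarbenium ion (the racemic acetal centre is erased, so the process is enantioconvergent, and the catalyst antipode is fixed by the sense of induction found); C3 is set relative to C2 by the chair-like transition state with the aryl group equatorial and by ready epimerisation to the trans diequatorial ketol. The step needs the enediol to react through C3 and not through the aryl-bearing carbon, which regeneration of the conjugated 2-alkoxyaryl ketone should secure, as in direct aldol reactions of 2-hydroxyacetophenones.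

Step 4
Reactants: 7 (2R,3R)-5,7-bis(benzyloxy)-2-[3,4-bis(benzyloxy)phenyl]-3-hydroxychroman-4-one
Product: 8 (2R,3S,4R)-5,7-bis(benzyloxy)-2-[3,4-bis(benzyloxy)phenyl]chroman-3,4-diol
Conditions: NaBH4, THF/EtOH, 0 °C to rt
Reagents that add atoms: none
Why: Borohydride reduction of the aryl ketone should give mainly the 2,3-trans-3,4-trans diol, as is usual for dihydroflavonols; the C4 configuration is of no consequence because C4 is ionised in step 6.

Step 5
Reactants: 9 (+)-catechin
Product: 10 5,7,3',4'-tetra-O-benzyl-(+)-catechin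
Conditions: BnBr (4.4 eq), K2CO3, DMF, 0 °C to rt
Reagents that add atoms: benzyl bromide BrCc1ccccc1
Why: Williamson etherification of the four phenols with carbonate base leaves the secondary 3-OH free and does not touch C2 or C3.

Step 6
Reactants: 8 (2R,3S,4R)-5,7-bis(benzyloxy)-2-[3,4-bis(benzyloxy)phenyl]chroman-3,4-diol; 10 5,7,3',4'-tetra-O-benzyl-(+)-catechin
Product: 11 octa-O-benzyl catechin-(4α→8)-catechin (upper unit 2R,3S,4S; both 3-OH free)
Conditions: 10 (4 eq), TMSOTf (10 mol%), 4 Å MS, CH2Cl2, -78 to -40 °C; Et3N quench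
Reagents that add atoms: none
Why: Acid ionisation of the C4 hydroxyl gives the A-ring-stabilised flavan-4-yl cation, which the excess nucleophile should attack through its most nucleophilic C8 on the face anti to the 3-oxygen (3,4-trans, 4α), a Friedel–Crafts-type interflavan coupling established for benzylated catechins.

Step 7
Reactants: 12 (+)-gallocatechin
Product: 13 5,7,3',4',5'-penta-O-benzyl-(+)-gallocatechin
Conditions: BnBr (5.5 eq), K2CO3, DMF, 0 °C to rt
Reagents that add atoms: benzyl bromide BrCc1ccccc1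
Why: Williamson etherification of the five phenols leaves the 3-OH free and the stereocentres untouched.

Step 8
Reactants: 13 5,7,3',4',5'-penta-O-benzyl-(+)-gallocatechin
Product: 14 (2R,3S,4S)-5,7-bis(benzyloxy)-4-(2-ethoxyethoxy)-2-[3,4,5-tris(benzyloxy)phenyl]chroman-3-ol
Conditions: DDQ (2 eq), 2-ethoxyethanol (5 eq), CH2Cl2, rt
Reagents that add atoms: 2-ethoxyethanol CCOCCO
Why: DDQ benzylic oxidation: hydride abstraction at C4 (activated by the 5,7-dialkoxy A ring) gives a quinone-methide-type cation that the alcohol traps anti to the 2-aryl group (4β ether), the standard C4 activation of benzylated flavan-3-ols.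

Step 9
Reactants: 14 (2R,3S,4S)-5,7-bis(benzyloxy)-4-(2-ethoxyethoxy)-2-[3,4,5-tris(benzyloxy)phenyl]chroman-3-ol; 11 octa-O-benzyl catechin-(4α→8)-catechin
Product: 15 trideca-O-benzyl gallocatechin-(4α→8)-catechin-(4α→8)-catechin (three 3-OH free)
Conditions: 11 (3 eq), TMSOTf (10 mol%), CH2Cl2, -78 °C; Et3N quench
Reagents that add atoms: none
Why: TMSOTf-catalysed ionisation of the C4 ether gives the gallocatechin flavan-4-yl cation, which C8 of the upper unit of the dimer (its most nucleophilic free position, dimer in excess) should attack anti to the 3-OH (4α), a Friedel–Crafts interflavan coupling as used for procyanidin trimers.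

Step 10
Reactants: 15 trideca-O-benzyl gallocatechin-(4α→8)-catechin-(4α→8)-catechin
Product: 16 gallocatechin-(4α→8)-catechin-(4α→8)-catechin (target)
Conditions: H2 (1 atm), Pd(OH)2/C, THF/MeOH/H2O, rt; filtration, lyophilisation
Reagents that add atoms: none
Why: Hydrogenolysis of the thirteen benzyl ethers over Pearlman's catalyst is neutral, so the acid-sensitive interflavan bonds and all stereocentres should survive.

**Compound list**

1 | 1-[2,4-bis(benzyloxy)-6-hydroxyphenyl]ethan-1-one | CC(=O)c1c(O)cc(OCc2ccccc2)cc1OCc1ccccc1 | starting material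
2 | {1-[2,4-bis(benzyloxy)-6-(trimethylsilyloxy)phenyl]ethenyloxy}trimethylsilane (bis-TMS enol ether) | C=C(O[Si](C)(C)C)c1c(O[Si](C)(C)C)cc(OCc2ccccc2)cc1OCc1ccccc1 | intermediate
3 | 1-[2,4-bis(benzyloxy)-6-(trimethylsilyloxy)phenyl]-2-(trimethylsilyloxy)ethan-1-one | O=C(CO[Si](C)(C)C)c1c(O[Si](C)(C)C)cc(OCc2ccccc2)cc1OCc1ccccc1 | intermediate
4 | 1-[2,4-bis(benzyloxy)-6-hydroxyphenyl]-2-hydroxyethan-1-one | O=C(CO)c1c(O)cc(OCc2ccccc2)cc1OCc1ccccc1 | intermediate
5 | 3,4-bis(benzyloxy)benzaldehyde | O=Cc1ccc(OCc2ccccc2)c(OCc2ccccc2)c1 | starting material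
6 | (±)-6,8-bis(benzyloxy)-2-[3,4-bis(benzyloxy)phenyl]-2H-1,3-benzodioxepin-5(4H)-one | O=C1COC(c2ccc(OCc3ccccc3)c(OCc3ccccc3)c2)Oc2cc(OCc3ccccc3)cc(OCc3ccccc3)c21 | intermediate
7 | (2R,3R)-5,7-bis(benzyloxy)-2-[3,4-bis(benzyloxy)phenyl]-3-hydroxychroman-4-one | O=C1c2c(OCc3ccccc3)cc(OCc3ccccc3)cc2O[C@H](c2ccc(OCc3ccccc3)c(OCc3ccccc3)c2)[C@H]1O | intermediate
8 | (2R,3S,4R)-5,7-bis(benzyloxy)-2-[3,4-bis(benzyloxy)phenyl]chroman-3,4-diol | O[C@@H]1c2c(OCc3ccccc3)cc(OCc3ccccc3)cc2O[C@H](c2ccc(OCc3ccccc3)c(OCc3ccccc3)c2)[C@H]1O | intermediate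
9 | (+)-catechin, (2R,3S) | Oc1cc(O)c2c(c1)O[C@H](c1ccc(O)c(O)c1)[C@@H](O)C2 | starting material
10 | 5,7,3',4'-tetra-O-benzyl-(+)-catechin | c1ccccc1COc1cc(OCc2ccccc2)c2c(c1)O[C@H](c1ccc(OCc3ccccc3)c(OCc3ccccc3)c1)[C@@H](O)C2 | intermediate
11 | octa-O-benzyl catechin-(4α→8)-catechin | c1ccccc1COc1cc(OCc2ccccc2)c2c(c1)O[C@H](c1ccc(OCc3ccccc3)c(OCc3ccccc3)c1)[C@@H](O)[C@@H]2c1c(OCc2ccccc2)cc(OCc2ccccc2)c2c1O[C@H](c1ccc(OCc3ccccc3)c(OCc3ccccc3)c1)[C@@H](O)C2 | intermediate
12 | (+)-gallocatechin, (2R,3S) | Oc1cc(O)c2c(c1)O[C@H](c1cc(O)c(O)c(O)c1)[C@@H](O)C2 | starting material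
13 | 5,7,3',4',5'-penta-O-benzyl-(+)-gallocatechin | c1ccccc1COc1cc(OCc2ccccc2)c2c(c1)O[C@H](c1cc(OCc3ccccc3)c(OCc3ccccc3)c(OCc3ccccc3)c1)[C@@H](O)C2 | intermediate
14 | (2R,3S,4S)-5,7-bis(benzyloxy)-4-(2-ethoxyethoxy)-2-[3,4,5-tris(benzyloxy)phenyl]chroman-3-ol | CCOCCO[C@H]1c2c(OCc3ccccc3)cc(OCc3ccccc3)cc2O[C@H](c2cc(OCc3ccccc3)c(OCc3ccccc3)c(OCc3ccccc3)c2)[C@H]1O | intermediate
15 | trideca-O-benzyl gallocatechin-(4α→8)-catechin-(4α→8)-catechin | c1ccccc1COc1cc(OCc2ccccc2)c2c(c1)O[C@H](c1cc(OCc3ccccc3)c(OCc3ccccc3)c(OCc3ccccc3)c1)[C@@H](O)[C@@H]2c1c(OCc2ccccc2)cc(OCc2ccccc2)c2c1O[C@H](c1ccc(OCc3ccccc3)c(OCc3ccccc3)c1)[C@@H](O)[C@@H]2c1c(OCc2ccccc2)cc(OCc2ccccc2)c2c1O[C@H](c1ccc(OCc3ccccc3)c(OCc3ccccc3)c1)[C@@H](O)C2 | intermediate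
16 | gallocatechin-(4α→8)-catechin-(4α→8)-catechin | Oc1cc(O)c2c(c1)O[C@H](c1cc(O)c(O)c(O)c1)[C@@H](O)[C@@H]2c1c(O)cc(O)c2c1O[C@H](c1ccc(O)c(O)c1)[C@@H](O)[C@@H]2c1c(O)cc(O)c2c1O[C@H](c1ccc(O)c(O)c1)[C@@H](O)C2 | target

**Step count and risks**

Total steps: 10. Longest linear sequence: 7 (steps 1, 2, 3, 4, 6, 9, 10).

Steps most likely to fail:

1. Step 3 (proposed new method). The ion pair may give poor enantioface discrimination. The enediol may also close through its aryl-bearing carbon to a five-membered α-hydroxy aldehyde that dehydrates, or the cation may be captured intermolecularly by an arene. Any minor enantiomer that survives would give a diastereomeric dimer in step 6, which should be separable there. Fallback with known chemistry: starting from 10, DDQ oxidation at C4 in the presence of 2-ethoxyethanol should give (2R,3S,4S)-4-(2-ethoxyethoxy)-5,7,3',4'-tetra-O-benzylcatechin F1. TMSOTf-catalysed coupling of F1 with an excess of 10 then gives dimer 11, where the route is rejoined; steps 1 to 4 are then not used.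

2. Step 2. The chelated, weakly nucleophilic phenol may fail to close the seven-membered ring, or the acetal may ionise during the reaction or on silica and rearrange without stereocontrol. Fallback: starting from 4, selective O-alkylation of the phenol with 3,4-bis(benzyloxy)benzyl chloride (K2CO3, DMF) should give 1-{2,4-bis(benzyloxy)-6-[(3,4-bis(benzyloxy)benzyl)oxy]phenyl}-2-hydroxyethan-1-one F2. Anhydrous DDQ (CH2Cl2, 4 Å MS) then abstracts the benzylic hydride of this electron-rich benzyl ether, and the primary hydroxyl traps the oxocarbenium ion. This is oxidative acetal formation as known for p-alkoxybenzyl ethers next to a hydroxyl; it gives 6 under neutral conditions, and the route is rejoined at 6.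

3. Step 9. The electrophile may self-condense, and over-alkylation at C6 positions or on the product may give oligomer mixtures. Fallback with a blocking group: starting from 13, NBS bromination at C8 should give 8-bromo-penta-O-benzylgallocatechin F3. DDQ with 2-ethoxyethanol gives the 8-bromo C4 ether F4, which can no longer react through its own C8. TMSOTf coupling of F4 with 11 gives the 8-bromo trimer F5. Hydrogenolysis (H2, Pd(OH)2/C, Et3N) removes the benzyl groups and the C8–Br bond together and rejoins the route at 16.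

**Further compounds**

F1 | step 3 | (2R,3S,4S)-5,7-bis(benzyloxy)-2-[3,4-bis(benzyloxy)phenyl]-4-(2-ethoxyethoxy)chroman-3-ol | CCOCCO[C@H]1c2c(OCc3ccccc3)cc(OCc3ccccc3)cc2O[C@H](c2ccc(OCc3ccccc3)c(OCc3ccccc3)c2)[C@H]1O
F2 | step 2 | 1-{2,4-bis(benzyloxy)-6-[(3,4-bis(benzyloxy)benzyl)oxy]phenyl}-2-hydroxyethan-1-one | O=C(CO)c1c(OCc2ccc(OCc3ccccc3)c(OCc3ccccc3)c2)cc(OCc2ccccc2)cc1OCc1ccccc1
F3 | step 9 | (2R,3S)-8-bromo-5,7-bis(benzyloxy)-2-[3,4,5-tris(benzyloxy)phenyl]chroman-3-ol | c1ccccc1COc1cc(OCc2ccccc2)c2c(c1Br)O[C@H](c1cc(OCc3ccccc3)c(OCc3ccccc3)c(OCc3ccccc3)c1)[C@@H](O)C2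
F4 | step 9 | (2R,3S,4S)-8-bromo-5,7-bis(benzyloxy)-4-(2-ethoxyethoxy)-2-[3,4,5-tris(benzyloxy)phenyl]chroman-3-ol | CCOCCO[C@H]1c2c(OCc3ccccc3)cc(OCc3ccccc3)c(Br)c2O[C@H](c2cc(OCc3ccccc3)c(OCc3ccccc3)c(OCc3ccccc3)c2)[C@H]1O
F5 | step 9 | trideca-O-benzyl 8-bromogallocatechin-(4α→8)-catechin-(4α→8)-catechin | c1ccccc1COc1cc(OCc2ccccc2)c2c(c1Br)O[C@H](c1cc(OCc3ccccc3)c(OCc3ccccc3)c(OCc3ccccc3)c1)[C@@H](O)[C@@H]2c1c(OCc2ccccc2)cc(OCc2ccccc2)c2c1O[C@H](c1ccc(OCc3ccccc3)c(OCc3ccccc3)c1)[C@@H](O)[C@@H]2c1c(OCc2ccccc2)cc(OCc2ccccc2)c2c1O[C@H](c1ccc(OCc3ccccc3)c(OCc3ccccc3)c1)[C@@H](O)C2
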